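## Retrosynthetic overview

1. Target 19 ⇒ vinyl carbinol 15 + lactam enol tosylate 17 (hydroboration, B-alkyl Suzuki coupling); the lactam ring is brought in intact, last.
2. 15 ⇒ dione 12: C6 by hydride from the α face, then acetate; C9 by equatorial vinyl addition.
3. 12 ⇒ keto-aldehyde 10: the formyl group is a traceless activator, removed by aerobic deformylation; C8 is set by equilibration.
4. 10 ⇒ acyclic silyloxy-trienal 8: one enantioselective intramolecular [4+2] forms C5–C10 and C8–C9, so ring A and ring B form together and the C10 quaternary centre is set.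
5. 8 ⇒ geranyl acetate 3 + pentenone 1; alkylation of a tertiary chloride installs the gem-dimethyl carbon.

Assumptions: labdane numbering is used for all bicyclic compounds (decalin C1–C10, side chain from C11, β = face of the C10 methyl). The (R)-configured catalyst in step 6 is taken to give the 10β-methyl series; if the first run shows the opposite sense, its (S)-antipode is used with no other change.

## Route

Step 1
Reactants: 1 (E)-pent-3-en-2-one
Product: 2 (E)-2-(trimethylsilyloxy)penta-1,3-diene
Conditions: LiN(i-Pr)2, THF, −78 °C; then Me3SiCl, −78 °C → rt; distil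
Reagents that add atoms: chlorotrimethylsilane, C[Si](C)(C)Cl
Why: kinetic deprotonation of the methyl group gives the cross-conjugated lithium dienolate, which is O-silylated (silyl enol ether formation); the E alkene is untouched.

Step 2
Reactants: 3 geranyl acetate
Product: 4 (2E)-7-chloro-3,7-dimethyloct-2-en-1-yl acetate
Conditions: HCl (gas, 1.1 equiv), CH2Cl2, −30 °C
Reagents that add atoms: hydrogen chloride, Cl
Why: Markovnikov hydrochlorination; only the remote electron-rich trisubstituted alkene is protonated, the 2,3-alkene being deactivated by the allylic acetate.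

Step 3
Reactants: 4 (2E)-7-chloro-3,7-dimethyloct-2-en-1-yl acetate; 2 (E)-2-(trimethylsilyloxy)penta-1,3-diene
Product: 6 (2E,8Z,10E)-3,7,7-trimethyl-9-(triisopropylsilyloxy)dodeca-2,8,10-trien-1-yl acetate, via enone acetate 5 (not isolated)
Conditions: 2 (2 equiv), ZnCl2 (15 mol %), CH2Cl2, −40 → 0 °C; then Et3N, i-Pr3SiOTf, 0 °C → rt
Reagents that add atoms: triisopropylsilyl trifluoromethanesulfonate, CC(C)[Si](C(C)C)(C(C)C)OS(=O)(=O)C(F)(F)F
Why: ZnCl2 ionises the tertiary chloride and the cation is captured at the CH2 terminus of the silyl dienol ether (Reetz α-tert-alkylation, SN1), then kinetic soft enolisation at the α′-CH2 gives the cross-conjugated (Z)-silyl dienol ether with the quaternary carbon trans to the propenyl group.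

Step 4
Reactants: 6 (2E,8Z,10E)-3,7,7-trimethyl-9-(triisopropylsilyloxy)dodeca-2,8,10-trien-1-yl acetate
Product: 7 (2E,8Z,10E)-3,7,7-trimethyl-9-(triisopropylsilyloxy)dodeca-2,8,10-trien-1-ol
Conditions: K2CO3 (0.2 equiv), MeOH, 0 °C
Reagents that add atoms: none
Why: base-catalysed transesterification of the acetate; the bulky silyl enol ether survives mild methanolic carbonate and no free enone is present to take up methoxide.

Step 5
Reactants: 7 (2E,8Z,10E)-3,7,7-trimethyl-9-(triisopropylsilyloxy)dodeca-2,8,10-trien-1-ol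
Product: 8 (2E,8Z,10E)-3,7,7-trimethyl-9-(triisopropylsilyloxy)dodeca-2,8,10-trienal
Conditions: MnO2 (activated, 15 equiv), CH2Cl2, rt; use at once
Reagents that add atoms: none
Why: selective allylic alcohol oxidation under neutral conditions, which keeps the E enal geometry and spares the silyl dienol ether.

Step 6
Reactants: 8 (2E,8Z,10E)-3,7,7-trimethyl-9-(triisopropylsilyloxy)dodeca-2,8,10-trienal
Product: 10 4,4,8β,10β-tetramethyl-6-oxo-trans-decalin-9β-carbaldehyde (H-5 α), via silyl enol ether cycloadduct 9 (not isolated)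
Conditions: (R)-1-(2-methylphenyl)-3,3-diphenyltetrahydro-1H,3H-pyrrolo[1,2-c][1,3,2]oxazaborole (C24H24BNO, 20 mol %) + HN(SO2CF3)2 (18 mol %), CH2Cl2 (0.02 M), −78 → −20 °C; then HF·pyridine, THF, 0 °C
Reagents that add atoms: none
Why: Proposed new method: the boron-bound E-enal (organised by the formyl C–H···O contact) is attacked at its β-carbon C10 by the nucleophilic C5 terminus of the tethered 2-silyloxydiene, and ring B closes at C8–C9 in an asynchronous endo intramolecular Diels–Alder reaction helped by the gem-dimethyl tether; face shielding by the catalyst fixes the C10 quaternary centre, the endo mode gives the trans ring fusion with 8-Me and 9-CHO β (C8 and C9 are reset in step 7), and the closest known chemistry is the cationic-oxazaborolidine-catalysed Diels–Alder reaction of 2-(triisopropylsilyloxy)butadiene with enals and of tethered trienals, together with Lewis-acid cycloadditions of hindered silyloxydienes with β,β-disubstituted enones, whereas a β,β-disubstituted enal has not been used in the enantioselective variant.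

Step 7
Reactants: 10 4,4,8β,10β-tetramethyl-6-oxo-trans-decalin-9β-carbaldehyde
Product: 12 4,4,8α,10β-tetramethyl-trans-decalin-6,9-dione (H-5 α, H-8 β), via 8β-methyl dione 11 (not isolated)
Conditions: O2 (1 atm), Cu(OAc)2 (10 mol %), 2,2′-bipyridine (10 mol %), 1,4-diazabicyclo[2.2.2]octane (1 equiv), DMF, 40 °C; then NaOMe (0.3 equiv), MeOH, rt
Reagents that add atoms: dioxygen, O=O
Why: aerobic copper-catalysed oxidative deformylation of an α,α-disubstituted aldehyde (enolate oxygenation to the α-hydroperoxy aldehyde, then C–C cleavage to ketone and formate), after which NaOMe epimerises C8 through the C9 enolate to the equatorial 8α-methyl, relieving the syn-diaxial clash with the C10 methyl, while H-5, flanked by two quaternary carbons, is not exchanged.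

Step 8
Reactants: 12 4,4,8α,10β-tetramethyl-trans-decalin-6,9-dione
Product: 13 6β-hydroxy-4,4,8α,10β-tetramethyl-trans-decalin-9-one
Conditions: LiBH(s-Bu)3 (1.1 equiv), THF, −78 °C; then H2O
Reagents that add atoms: none
Why: chemo- and stereoselective ketone reduction; the bulky hydride reaches only the C6 carbonyl (C9 is flanked by a quaternary and a tertiary carbon) and only from the α face, the β face being blocked by the axial C4 and C10 methyls, so the axial 6β-alcohol forms.

Step 9
Reactants: 13 6β-hydroxy-4,4,8α,10β-tetramethyl-trans-decalin-9-one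
Product: 14 4,4,8α,10β-tetramethyl-9β-vinyl-trans-decalin-6β,9α-diol
Conditions: CeCl3 (anhydrous, 3 equiv), CH2=CHMgBr (3 equiv), THF, −78 → 0 °C; then H2O
Reagents that add atoms: vinylmagnesium bromide, C=C[Mg]Br
Why: 1,2-addition of a vinylcerium reagent, whose low basicity suits the hindered enolisable ketone; as with 2,2,6-trimethylcyclohexanones the carbon nucleophile enters equatorially, trans to the 8α-methyl, so the vinyl group is β (equatorial) and the new hydroxyl α (axial).

Step 10
Reactants: 14 4,4,8α,10β-tetramethyl-9β-vinyl-trans-decalin-6β,9α-diol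
Product: 15 6β-acetoxy-4,4,8α,10β-tetramethyl-9β-vinyl-trans-decalin-9α-ol
Conditions: Ac2O (3 equiv), 4-(dimethylamino)pyridine (0.2 equiv), pyridine, 40 °C
Reagents that add atoms: acetic anhydride, CC(=O)OC(C)=O
Why: nucleophile-catalysed acylation of the secondary 6β-alcohol; the tertiary 9α-alcohol does not react under these conditions and no stereocentre changes.

Step 11
Reactants: 16 pyrrolidine-2,4-dione
Product: 17 5-oxo-2,5-dihydro-1H-pyrrol-3-yl 4-methylbenzenesulfonate
Conditions: TsCl (1.05 equiv), Et3N (1.2 equiv), CH2Cl2, 0 °C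
Reagents that add atoms: p-toluenesulfonyl chloride, Cc1ccc(cc1)S(Cl)(=O)=O
Why: O-sulfonylation of the enol of a vinylogous acid (pKa about 6), far faster than reaction at the lactam nitrogen.

Step 12
Reactants: 15 6β-acetoxy-4,4,8α,10β-tetramethyl-9β-vinyl-trans-decalin-9α-ol; 17 5-oxo-2,5-dihydro-1H-pyrrol-3-yl 4-methylbenzenesulfonate
Product: 19 (1R,3R,4R,4aS,8aS)-4-hydroxy-3,4a,8,8-tetramethyl-4-[2-(5-oxo-2,5-dihydro-1H-pyrrol-3-yl)ethyl]decahydronaphthalen-1-yl acetate, via alkylborane 18 (not isolated)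
Conditions: 9-borabicyclo[3.3.1]nonane (2.5 equiv), THF, rt → 50 °C; then 17, Pd(OAc)2 (5 mol %), 2-dicyclohexylphosphino-2′,6′-dimethoxybiphenyl (10 mol %), K3PO4 (3 equiv), H2O, THF, 50 °C
Reagents that add atoms: none
Why: anti-Markovnikov hydroboration of the monosubstituted alkene, then B-alkyl Suzuki–Miyaura coupling at the activated (β-acyl) enol tosylate; the phosphate base leaves the hindered acetate and the lactam intact and no stereocentre is involved.

## Compound list

1 | (E)-pent-3-en-2-one | C/C=C/C(C)=O | starting material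
2 | (E)-2-(trimethylsilyloxy)penta-1,3-diene | C/C=C/C(=C)O[Si](C)(C)C | intermediate
3 | geranyl acetate, (2E)-3,7-dimethylocta-2,6-dien-1-yl acetate | CC(C)=CCC/C(C)=C/COC(C)=O | starting material
4 | (2E)-7-chloro-3,7-dimethyloct-2-en-1-yl acetate | CC(C)(Cl)CCC/C(C)=C/COC(C)=O | intermediate
5 | (2E,10E)-3,7,7-trimethyl-9-oxododeca-2,10-dien-1-yl acetate | C/C=C/C(=O)CC(C)(C)CCC/C(C)=C/COC(C)=O | intermediate
6 | (2E,8Z,10E)-3,7,7-trimethyl-9-(triisopropylsilyloxy)dodeca-2,8,10-trien-1-yl acetate | C/C=C/C(O[Si](C(C)C)(C(C)C)C(C)C)=C/C(C)(C)CCC/C(C)=C/COC(C)=O | intermediate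
7 | (2E,8Z,10E)-3,7,7-trimethyl-9-(triisopropylsilyloxy)dodeca-2,8,10-trien-1-ol | C/C=C/C(O[Si](C(C)C)(C(C)C)C(C)C)=C/C(C)(C)CCC/C(C)=C/CO | intermediate
8 | (2E,8Z,10E)-3,7,7-trimethyl-9-(triisopropylsilyloxy)dodeca-2,8,10-trienal | C/C=C/C(O[Si](C(C)C)(C(C)C)C(C)C)=C/C(C)(C)CCC/C(C)=C/C=O | intermediate
9 | 4,4,8β,10β-tetramethyl-6-(triisopropylsilyloxy)-trans-octal-6-ene-9β-carbaldehyde (H-5 α, H-9 α) | CC(C)[Si](C(C)C)(C(C)C)OC1=C[C@H](C)[C@H](C=O)[C@@]2(C)CCCC(C)(C)[C@H]12 | intermediate
10 | 4,4,8β,10β-tetramethyl-6-oxo-trans-decalin-9β-carbaldehyde (H-5 α) | O=C1C[C@H](C)[C@H](C=O)[C@@]2(C)CCCC(C)(C)[C@H]12 | intermediate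
11 | 4,4,8β,10β-tetramethyl-trans-decalin-6,9-dione (H-5 α) | O=C1C[C@H](C)C(=O)[C@@]2(C)CCCC(C)(C)[C@H]12 | intermediate
12 | 4,4,8α,10β-tetramethyl-trans-decalin-6,9-dione (H-5 α, H-8 β) | O=C1C[C@@H](C)C(=O)[C@@]2(C)CCCC(C)(C)[C@H]12 | intermediate
13 | 6β-hydroxy-4,4,8α,10β-tetramethyl-trans-decalin-9-one | O[C@@H]1C[C@@H](C)C(=O)[C@@]2(C)CCCC(C)(C)[C@H]12 | intermediate
14 | 4,4,8α,10β-tetramethyl-9β-vinyl-trans-decalin-6β,9α-diol | O[C@@H]1C[C@@H](C)[C@](O)(C=C)[C@@]2(C)CCCC(C)(C)[C@H]12 | intermediate
15 | 6β-acetoxy-4,4,8α,10β-tetramethyl-9β-vinyl-trans-decalin-9α-ol | CC(=O)O[C@@H]1C[C@@H](C)[C@](O)(C=C)[C@@]2(C)CCCC(C)(C)[C@H]12 | intermediate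
16 | pyrrolidine-2,4-dione | O=C1CNC(=O)C1 | starting material
17 | 5-oxo-2,5-dihydro-1H-pyrrol-3-yl 4-methylbenzenesulfonate | Cc1ccc(cc1)S(=O)(=O)OC1=CC(=O)NC1 | intermediate
18 | 9-[2-(6β-acetoxy-9α-hydroxy-4,4,8α,10β-tetramethyl-trans-decalin-9β-yl)ethyl]-9-borabicyclo[3.3.1]nonane | CC(=O)O[C@@H]1C[C@@H](C)[C@](O)(CCB3C4CCCC3CCC4)[C@@]2(C)CCCC(C)(C)[C@H]12 | intermediate
19 | CNP0546323.1, (1R,3R,4R,4aS,8aS)-4-hydroxy-3,4a,8,8-tetramethyl-4-[2-(5-oxo-2,5-dihydro-1H-pyrrol-3-yl)ethyl]decahydronaphthalen-1-yl acetate (6β-acetoxy-9α-hydroxy, 8α-methyl, 10β-methyl, H-5 α) | CC(=O)O[C@@H]1C[C@@H](C)[C@](O)(CCC2=CC(=O)NC2)[C@@]2(C)CCCC(C)(C)[C@H]12 | target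

## Step count and risks

Total steps: 12. Longest linear sequence: 10 steps (3 → 4 → 6 → 7 → 8 → 10 → 12 → 13 → 14 → 15 → 19, i.e. steps 2–10 and 12).

Three steps most likely to fail:

**Step 6 (key cyclisation).** The β,β-disubstituted enal may react too slowly with the chiral catalyst or give low enantiomeric excess. The fallback sets out from 8 and returns at 13; it obtains the single enantiomer by classical resolution instead of catalysis. The same cyclisation is promoted with the achiral Lewis acid Me2AlCl (1.2 equiv, CH2Cl2, −78 → 0 °C, HF·pyridine work-up). It then gives 10 together with its mirror image, the ent-keto-aldehyde F4, formed through 9 and the ent-cycloadduct F3. Steps 7 and 8, run unchanged on the racemate, give 13 together with the ent-hydroxy ketone F7, by way of 11 and 12 and their mirror images, the ent-8β-methyl dione F5 and the ent-dione F6. Acylation with (1S)-camphanoyl chloride (pyridine, 4-(dimethylamino)pyridine, 60 °C) gives the diastereomeric esters, the camphanate of 13 F8 and the camphanate of ent-13 F9. These are separated by chromatography or crystallisation, and K2CO3 in MeOH cleaves F8 back to enantiopure 13.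

**Step 3 (tertiary alkylation).** Under ZnCl2 the silyl dienol ether 2 can add to the product enone 5 (Mukaiyama–Michael oligomers), and the tertiary cation can cyclise onto the internal alkene. The fallback sets out from 4 and returns at 5; it builds the enone by aldol condensation instead of carrying it in the nucleophile. Compound 4 is alkylated with commercial isopropenyloxytrimethylsilane (large excess, ZnCl2 cat., CH2Cl2, −40 °C) to the methyl ketone (2E)-3,7,7-trimethyl-9-oxodec-2-en-1-yl acetate F1, which is not a Michael acceptor. A boron aldol reaction (Bu2BOTf, i-Pr2NEt, then CH3CHO; enolisation on the methyl side) gives the β-hydroxy ketone (2E)-11-hydroxy-3,7,7-trimethyl-9-oxododec-2-en-1-yl acetate F2. Dehydration with p-toluenesulfonic acid (cat., toluene, 50 °C) gives 5, which is silylated as in the second half of step 3.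

**Step 9 (vinyl addition).** The nucleophile may attack from the α face (giving the 9-epimer) or simply enolise the ketone. The fallback sets out from 13 and returns at 14; it delivers oxygen, not carbon, to C9 from the α face. Wittig methylenation (Ph3P=CH2, 3 equiv, toluene, 80 °C) gives the exocyclic alkene 6β-hydroxy-4,4,8α,10β-tetramethyl-9-methylene-trans-decalin F10. Epoxidation (mCPBA, NaHCO3, CH2Cl2, 0 °C) from the open α face gives the spiro-epoxide F11 (oxygen α, CH2 β). Excess dimethylsulfonium methylide (Me3S+ I−, n-BuLi, THF, −10 °C → rt) opens the epoxide at its CH2 and loses Me2S, giving the one-carbon-homologated allylic alcohol 14.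

## Further compounds

F1 | step 3 | (2E)-3,7,7-trimethyl-9-oxodec-2-en-1-yl acetate | CC(=O)CC(C)(C)CCC/C(C)=C/COC(C)=O
F2 | step 3 | (2E)-11-hydroxy-3,7,7-trimethyl-9-oxododec-2-en-1-yl acetate (racemic at C11) | CC(O)CC(=O)CC(C)(C)CCC/C(C)=C/COC(C)=O
F3 | step 6 | ent-cycloadduct, mirror image of 9 | CC(C)[Si](C(C)C)(C(C)C)OC1=C[C@@H](C)[C@@H](C=O)[C@]2(C)CCCC(C)(C)[C@@H]12
F4 | step 6 | ent-keto-aldehyde, mirror image of 10 | O=C1C[C@@H](C)[C@@H](C=O)[C@]2(C)CCCC(C)(C)[C@@H]12
F5 | step 6 | ent-8β-methyl dione, mirror image of 11 | O=C1C[C@@H](C)C(=O)[C@]2(C)CCCC(C)(C)[C@@H]12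
F6 | step 6 | ent-dione, mirror image of 12 | O=C1C[C@H](C)C(=O)[C@]2(C)CCCC(C)(C)[C@@H]12
F7 | step 6 | ent-hydroxy ketone, mirror image of 13 | O[C@H]1C[C@H](C)C(=O)[C@]2(C)CCCC(C)(C)[C@@H]12
F8 | step 6 | (1S)-camphanate ester of 13 | O=C(O[C@@H]1C[C@@H](C)C(=O)[C@@]2(C)CCCC(C)(C)[C@H]12)[C@@]12CC[C@@](C)(C(=O)O1)C2(C)C
F9 | step 6 | (1S)-camphanate ester of ent-13 | O=C(O[C@H]1C[C@H](C)C(=O)[C@]2(C)CCCC(C)(C)[C@@H]12)[C@@]12CC[C@@](C)(C(=O)O1)C2(C)C
F10 | step 9 | 6β-hydroxy-4,4,8α,10β-tetramethyl-9-methylene-trans-decalin | O[C@@H]1C[C@@H](C)C(=C)[C@@]2(C)CCCC(C)(C)[C@H]12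
F11 | step 9 | 9α,11-epoxide of F10 (spiro-oxirane, oxygen α, CH2 β) | O[C@@H]1C[C@@H](C)[C@]3(CO3)[C@@]2(C)CCCC(C)(C)[C@H]12
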